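## Retrosynthetic overview

- Numbering: lactone O1, C2 (C=O), C3 (methyl-bearing), C4, C5. The side chain runs C6 to C18, with C18 on C3 of the furan ring. C7 (S) is the only stereocentre.
- The strategy rests on the C9–C10 single bond, which lies one carbon from the E-trisubstituted C11=C12 alkene. A carboxyl held temporarily on C9 makes C9–C10–C11=C12 a γ,δ-unsaturated acid, which is the product pattern of an Ireland–Claisen rearrangement.
- Key disconnection: C9–C10, back to an allylic ester of a citronellol-derived acid (C5–C9 plus the carboxyl, C7 from (S)-citronellol) with a furyl dienol (C10–C18). The carboxyl is then removed by a radical route.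
- Late disconnection: the butenolide ring comes from a (Z)-β-iodoenone and CO. C3, C4 and the 3-methyl group arrive as propyne on the C5 aldehyde.
- Ring order: the furan ring is bought in furan-3-carbaldehyde and carried throughout. The butenolide ring is the only ring made and is closed in the last step.

Key step: step 12

Remark: the carbinol carbons created by the three Grignard additions, and the temporary centre at C9, are carried as mixtures of configurations because each is erased later. (S)-Citronellol of high enantiomeric purity is assumed.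

## Route

Step 1
Reactants: 1 (S)-citronellol
Product: 2 tert-butyl{[(3S)-3,7-dimethyloct-6-en-1-yl]oxy}dimethylsilane
Conditions: TBSCl, imidazole, CH2Cl2, 0 °C to rt
Reagents that add atoms: tert-butyldimethylsilyl chloride, CC(C)(C)[Si](C)(C)Cl
Why: Imidazole-promoted silyl ether protection masks the C5 hydroxyl for the base and radical steps ahead and does not touch C7.

Step 2
Reactants: 2 tert-butyl{[(3S)-3,7-dimethyloct-6-en-1-yl]oxy}dimethylsilane
Product: 4 (4S)-6-{[tert-butyl(dimethyl)silyl]oxy}-4-methylhexanal, via ozonide 3 (not isolated)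
Conditions: O3, CH2Cl2, −78 °C; then Me2S, −78 °C to rt
Reagents that add atoms: ozone, [O-][O+]=O
Why: Ozonolysis with reductive work-up cleaves the only alkene through ozonide 3 and leaves the aldehyde carbon that becomes the temporary carboxyl on C9, well away from C7.

Step 3
Reactants: 4 (4S)-6-{[tert-butyl(dimethyl)silyl]oxy}-4-methylhexanal
Product: 5 (4S)-6-{[tert-butyl(dimethyl)silyl]oxy}-4-methylhexanoic acid
Conditions: NaClO2, NaH2PO4, 2-methylbut-2-ene, t-BuOH/H2O, rt
Reagents that add atoms: sodium chlorite, [Na+].[O-]Cl=O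
Why: The Pinnick oxidation works at mildly acidic pH that the TBS ether tolerates, and 2-methylbut-2-ene takes up the hypochlorous acid.

Step 4
Reactants: 6 furan-3-carbaldehyde; 7 ethyl (triphenylphosphoranylidene)acetate
Product: 8 ethyl (2E)-3-(furan-3-yl)prop-2-enoate
Conditions: CH2Cl2, rt
Reagents that add atoms: ethyl (triphenylphosphoranylidene)acetate (7), CCOC(=O)C=P(c1ccccc1)(c1ccccc1)c1ccccc1
Why: Wittig olefination with a stabilised ylide adds C17 and C16 to the aldehyde carbon C18, and its geometry is irrelevant because the alkene is saturated next.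

Step 5
Reactants: 8 ethyl (2E)-3-(furan-3-yl)prop-2-enoate
Product: 9 ethyl 3-(furan-3-yl)propanoate
Conditions: H2 (1 atm), 5% Pd/C, EtOAc, rt, stopped after one equivalent of H2
Reagents that add atoms: none
Why: In this heterogeneous catalytic hydrogenation the unhindered conjugated C=C should take up hydrogen much faster than the aromatic furan ring at 1 atm.

Step 6
Reactants: 9 ethyl 3-(furan-3-yl)propanoate
Product: 10 3-(furan-3-yl)propanal
Conditions: i-Bu2AlH (1.05 equiv), CH2Cl2, −78 °C; MeOH, then aq. potassium sodium tartrate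
Reagents that add atoms: none
Why: Partial ester reduction with i-Bu2AlH at −78 °C rests at the tetrahedral aluminium hemiacetal, which releases the aldehyde only on work-up.

Step 7
Reactants: 10 3-(furan-3-yl)propanal; 11 isopropenylmagnesium bromide
Product: 12 5-(furan-3-yl)-2-methylpent-1-en-3-ol (racemic)
Conditions: THF, −78 to 0 °C; aq. NH4Cl
Reagents that add atoms: isopropenylmagnesium bromide (11), CC(=C)[Mg]Br
Why: Grignard 1,2-addition installs C15, its methyl group and C14 as a 2-methylallylic alcohol, and the racemic carbinol centre is erased in step 8.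

Step 8
Reactants: 12 5-(furan-3-yl)-2-methylpent-1-en-3-ol; 13 triethyl orthoacetate
Product: 15 ethyl (4E)-7-(furan-3-yl)-4-methylhept-4-enoate, via ketene acetal 14 (not isolated)
Conditions: MeC(OEt)3 (excess), EtCO2H (cat.), 140 °C, EtOH distilled off
Reagents that add atoms: triethyl orthoacetate (13), CCOC(C)(OCC)OCC
Why: In the Johnson–Claisen rearrangement, acid-catalysed exchange and loss of ethanol give ketene acetal 14, whose chair [3,3] shift with the furylethyl group pseudo-equatorial forms C13–C14 and the E C15=C16 alkene.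

Step 9
Reactants: 15 ethyl (4E)-7-(furan-3-yl)-4-methylhept-4-enoate
Product: 16 (4E)-7-(furan-3-yl)-4-methylhept-4-enal
Conditions: i-Bu2AlH (1.05 equiv), CH2Cl2, −78 °C; MeOH, then aq. potassium sodium tartrate
Reagents that add atoms: none
Why: The same low-temperature partial ester reduction gives the C12 aldehyde without touching the isolated alkene or the furan.

Step 10
Reactants: 16 (4E)-7-(furan-3-yl)-4-methylhept-4-enal; 11 isopropenylmagnesium bromide
Product: 17 (6E)-9-(furan-3-yl)-2,6-dimethylnona-1,6-dien-3-ol (racemic)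
Conditions: THF, −78 to 0 °C; aq. NH4Cl
Reagents that add atoms: isopropenylmagnesium bromide (11), CC(=C)[Mg]Br
Why: A second Grignard 1,2-addition brings in C11, its methyl group and the terminal methylene C10, and the configuration at C12 is irrelevant because that carbon becomes sp2 in step 12.

Step 11
Reactants: 5 (4S)-6-{[tert-butyl(dimethyl)silyl]oxy}-4-methylhexanoic acid; 17 (6E)-9-(furan-3-yl)-2,6-dimethylnona-1,6-dien-3-ol
Product: 18 (6E)-9-(furan-3-yl)-2,6-dimethylnona-1,6-dien-3-yl (4S)-6-{[tert-butyl(dimethyl)silyl]oxy}-4-methylhexanoate (both carbinol epimers)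
Conditions: DCC, DMAP (cat.), CH2Cl2, 0 °C to rt
Reagents that add atoms: none
Why: In the Steglich esterification DMAP relays the activated acyl group to the secondary allylic alcohol under neutral conditions, so the allylic C–O bond never ionises and no transposition occurs.

Step 12
Reactants: 18 (6E)-9-(furan-3-yl)-2,6-dimethylnona-1,6-dien-3-yl (4S)-6-{[tert-butyl(dimethyl)silyl]oxy}-4-methylhexanoate
Product: 21 (4S)-6-{[tert-butyl(dimethyl)silyl]oxy}-2-[(2E,6E)-9-(furan-3-yl)-2,6-dimethylnona-2,6-dien-1-yl]-4-methylhexanoic acid (both C9 epimers), via silyl ketene acetal 19 (not isolated), via trimethylsilyl ester 20 (not isolated)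
Conditions: LiN(i-Pr)2 (1.3 equiv), THF, −78 °C; Me3SiCl, −78 °C to rt, then 55 °C; then H2O/THF, dilute citric acid
Reagents that add atoms: chlorotrimethylsilane, C[Si](C)(C)Cl (its silyl group stands in 19 and 20 and leaves again on work-up)
Why: The amide base removes a C9 proton of the only enolisable carbonyl, Me3SiCl traps the enolate on oxygen as 19, and on warming 19 undergoes a concerted suprafacial [3,3]-sigmatropic shift in which C9 bonds to the terminal methylene C10, the O–C12 bond breaks and the π bond moves to C11=C12, giving silyl ester 20 and, after hydrolysis, acid 21. The closest known reaction type is the Ireland–Claisen rearrangement of esters of 2-methylalk-1-en-3-ols to (E)-4-methylalk-4-enoic acids. No ring is closed, since the six-membered array exists only in the chair transition state. The one selectivity needed is the E geometry of C11=C12, secured by the C13 chain on C12 lying pseudo-equatorial, because the pseudo-axial placement would meet the OSiMe3 group of the ketene acetal carbon in a 1,3-diaxial contact. The new centre C9 forms as a mixture because neither the carbinol configuration nor the ketene acetal geometry is controlled, which is harmless since C9 becomes CH2 in step 14. C7 is γ to the carbonyl and is never deprotonated, so it keeps its S configuration, and the furan C–H bonds and the TBS ether are inert to the base at −78 °C.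

Step 13
Reactants: 21 (4S)-6-{[tert-butyl(dimethyl)silyl]oxy}-2-[(2E,6E)-9-(furan-3-yl)-2,6-dimethylnona-2,6-dien-1-yl]-4-methylhexanoic acid
Product: 22 2-sulfanylidenepyridin-1(2H)-yl ester of 21 (Barton ester, both C9 epimers)
Conditions: 1-hydroxypyridine-2(1H)-thione, DCC, DMAP (cat.), CH2Cl2, 0 °C to rt, dark
Reagents that add atoms: 1-hydroxypyridine-2(1H)-thione, ON1C=CC=CC1=S
Why: Carbodiimide coupling gives the O-acyl thiohydroxamate under neutral conditions that suit the α-branched acid, the furan and the silyl ether.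

Step 14
Reactants: 22 Barton ester of 21
Product: 23 tert-butyl{[(3S,7E,11E)-14-(furan-3-yl)-3,7,11-trimethyltetradeca-7,11-dien-1-yl]oxy}dimethylsilane
Conditions: t-BuSH (10 equiv), toluene, 250 W tungsten lamp, 10–20 °C
Reagents that add atoms: none
Why: In the Barton reductive decarboxylation light cleaves the N–O bond, the acyloxy radical loses CO2, and the secondary C9 radical should take hydrogen from the excess thiol faster than it can close reversibly (3-exo) on C11=C12, so the E geometry and C7 stay intact.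

Step 15
Reactants: 23 tert-butyl{[(3S,7E,11E)-14-(furan-3-yl)-3,7,11-trimethyltetradeca-7,11-dien-1-yl]oxy}dimethylsilane
Product: 24 (3S,7E,11E)-14-(furan-3-yl)-3,7,11-trimethyltetradeca-7,11-dien-1-ol
Conditions: Bu4NF, THF, rt
Reagents that add atoms: none
Why: Fluoride-mediated desilylation is driven by the Si–F bond and leaves alkenes and furan untouched.

Step 16
Reactants: 24 (3S,7E,11E)-14-(furan-3-yl)-3,7,11-trimethyltetradeca-7,11-dien-1-ol
Product: 25 (3S,7E,11E)-14-(furan-3-yl)-3,7,11-trimethyltetradeca-7,11-dienal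
Conditions: Dess–Martin periodinane, CH2Cl2, 0 °C to rt
Reagents that add atoms: none
Why: The Dess–Martin oxidation stops at the C5 aldehyde and spares the electron-rich furan and alkenes, and C7 is β to the carbonyl and cannot epimerise by enolisation.

Step 17
Reactants: 25 (3S,7E,11E)-14-(furan-3-yl)-3,7,11-trimethyltetradeca-7,11-dienal; 26 prop-1-yn-1-ylmagnesium bromide
Product: 27 (6S,10E,14E)-17-(furan-3-yl)-6,10,14-trimethylheptadeca-10,14-dien-2-yn-4-ol (both carbinol epimers)
Conditions: THF, −78 to 0 °C; aq. NH4Cl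
Reagents that add atoms: prop-1-yn-1-ylmagnesium bromide (26), CC#C[Mg]Br
Why: Alkynyl Grignard 1,2-addition attaches C4, C3 and the 3-methyl group to C5, and the new carbinol centre is removed in step 18.

Step 18
Reactants: 27 (6S,10E,14E)-17-(furan-3-yl)-6,10,14-trimethylheptadeca-10,14-dien-2-yn-4-ol
Product: 28 (6S,10E,14E)-17-(furan-3-yl)-6,10,14-trimethylheptadeca-10,14-dien-2-yn-4-one
Conditions: MnO2 (activated, excess), CH2Cl2, rt
Reagents that add atoms: none
Why: MnO2 oxidises the activated propargylic alcohol under neutral conditions, which avoids base-induced isomerisation of the ynone to an allenyl ketone.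

Step 19
Reactants: 28 (6S,10E,14E)-17-(furan-3-yl)-6,10,14-trimethylheptadeca-10,14-dien-2-yn-4-one
Product: 29 (2Z,6S,10E,14E)-17-(furan-3-yl)-2-iodo-6,10,14-trimethylheptadeca-2,10,14-trien-4-one
Conditions: NaI, AcOH, rt, dark, argon
Reagents that add atoms: sodium iodide, [Na+].[I-]
Why: In this conjugate hydroiodination of an ynone, iodide adds to C3 and the allenol is protonated anti to iodine, so under kinetic control iodine and the C5 carbonyl end up cis (Z).

Step 20
Reactants: 29 (2Z,6S,10E,14E)-17-(furan-3-yl)-2-iodo-6,10,14-trimethylheptadeca-2,10,14-trien-4-one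
Product: 30 (5Z)-5-[(2S,6E,10E)-13-(furan-3-yl)-2,6,10-trimethyltrideca-6,10-dien-1-ylidene]-3-methylfuran-2(5H)-one
Conditions: PdCl2(PPh3)2 (5 mol %), CO (1 atm), Et3N (2 equiv), DMF, 50 °C
Reagents that add atoms: carbon monoxide, [C-]#[O+]
Why: In this palladium-catalysed carbonylative lactonisation, zerovalent palladium formed in situ inserts into C3–I with retention, CO insertion gives the C2 acylpalladium, and the oxygen of the C5 enol, held cis by the Z alkene, attacks it while Et3N removes a C6 proton; this closes O1–C2 and should give the Z C5=C6 alkene, which keeps C7 away from C4–H.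

## Compound list

1 | (S)-citronellol, (3S)-3,7-dimethyloct-6-en-1-ol | OCC[C@@H](C)CCC=C(C)C | starting material
2 | tert-butyl{[(3S)-3,7-dimethyloct-6-en-1-yl]oxy}dimethylsilane | CC(C)(C)[Si](C)(C)OCC[C@@H](C)CCC=C(C)C | intermediate
3 | 3-[(3S)-5-{[tert-butyl(dimethyl)silyl]oxy}-3-methylpentyl]-5,5-dimethyl-1,2,4-trioxolane (ozonide, not isolated) | CC(C)(C)[Si](C)(C)OCC[C@@H](C)CCC1OOC(C)(C)O1 | intermediate
4 | (4S)-6-{[tert-butyl(dimethyl)silyl]oxy}-4-methylhexanal | CC(C)(C)[Si](C)(C)OCC[C@@H](C)CCC=O | intermediate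
5 | (4S)-6-{[tert-butyl(dimethyl)silyl]oxy}-4-methylhexanoic acid | CC(C)(C)[Si](C)(C)OCC[C@@H](C)CCC(=O)O | intermediate
6 | furan-3-carbaldehyde | O=Cc1ccoc1 | starting material
7 | ethyl (triphenylphosphoranylidene)acetate | CCOC(=O)C=P(c1ccccc1)(c1ccccc1)c1ccccc1 | starting material
8 | ethyl (2E)-3-(furan-3-yl)prop-2-enoate | CCOC(=O)/C=C/c1ccoc1 | intermediate
9 | ethyl 3-(furan-3-yl)propanoate | CCOC(=O)CCc1ccoc1 | intermediate
10 | 3-(furan-3-yl)propanal | O=CCCc1ccoc1 | intermediate
11 | isopropenylmagnesium bromide | CC(=C)[Mg]Br | starting material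
12 | 5-(furan-3-yl)-2-methylpent-1-en-3-ol (racemic) | CC(=C)C(O)CCc1ccoc1 | intermediate
13 | triethyl orthoacetate | CCOC(C)(OCC)OCC | starting material
14 | 3-{3-[(1-ethoxyethenyl)oxy]-4-methylpent-4-en-1-yl}furan (ketene acetal, not isolated) | C=C(OCC)OC(CCc1ccoc1)C(C)=C | intermediate
15 | ethyl (4E)-7-(furan-3-yl)-4-methylhept-4-enoate | CCOC(=O)CC/C(C)=C/CCc1ccoc1 | intermediate
16 | (4E)-7-(furan-3-yl)-4-methylhept-4-enal | O=CCC/C(C)=C/CCc1ccoc1 | intermediate
17 | (6E)-9-(furan-3-yl)-2,6-dimethylnona-1,6-dien-3-ol (racemic) | CC(=C)C(O)CC/C(C)=C/CCc1ccoc1 | intermediate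
18 | (6E)-9-(furan-3-yl)-2,6-dimethylnona-1,6-dien-3-yl (4S)-6-{[tert-butyl(dimethyl)silyl]oxy}-4-methylhexanoate (both carbinol epimers) | CC(C)(C)[Si](C)(C)OCC[C@@H](C)CCC(=O)OC(CC/C(C)=C/CCc1ccoc1)C(C)=C | intermediate
19 | trimethylsilyl ketene acetal of 18 (C9=C double bond, either geometry, not isolated) | CC(C)(C)[Si](C)(C)OCC[C@@H](C)CC=C(O[Si](C)(C)C)OC(CC/C(C)=C/CCc1ccoc1)C(C)=C | intermediate
20 | trimethylsilyl ester of 21 (both C9 epimers, not isolated) | CC(C)(C)[Si](C)(C)OCC[C@@H](C)CC(C(=O)O[Si](C)(C)C)C/C(C)=C/CC/C(C)=C/CCc1ccoc1 | intermediate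
21 | (4S)-6-{[tert-butyl(dimethyl)silyl]oxy}-2-[(2E,6E)-9-(furan-3-yl)-2,6-dimethylnona-2,6-dien-1-yl]-4-methylhexanoic acid (both C9 epimers) | CC(C)(C)[Si](C)(C)OCC[C@@H](C)CC(C(=O)O)C/C(C)=C/CC/C(C)=C/CCc1ccoc1 | intermediate
22 | 2-sulfanylidenepyridin-1(2H)-yl ester of 21 (Barton ester, both C9 epimers) | CC(C)(C)[Si](C)(C)OCC[C@@H](C)CC(C(=O)ON1C=CC=CC1=S)C/C(C)=C/CC/C(C)=C/CCc1ccoc1 | intermediate
23 | tert-butyl{[(3S,7E,11E)-14-(furan-3-yl)-3,7,11-trimethyltetradeca-7,11-dien-1-yl]oxy}dimethylsilane | CC(C)(C)[Si](C)(C)OCC[C@@H](C)CCC/C(C)=C/CC/C(C)=C/CCc1ccoc1 | intermediate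
24 | (3S,7E,11E)-14-(furan-3-yl)-3,7,11-trimethyltetradeca-7,11-dien-1-ol | OCC[C@@H](C)CCC/C(C)=C/CC/C(C)=C/CCc1ccoc1 | intermediate
25 | (3S,7E,11E)-14-(furan-3-yl)-3,7,11-trimethyltetradeca-7,11-dienal | O=CC[C@@H](C)CCC/C(C)=C/CC/C(C)=C/CCc1ccoc1 | intermediate
26 | prop-1-yn-1-ylmagnesium bromide | CC#C[Mg]Br | starting material
27 | (6S,10E,14E)-17-(furan-3-yl)-6,10,14-trimethylheptadeca-10,14-dien-2-yn-4-ol (both carbinol epimers) | CC#CC(O)C[C@@H](C)CCC/C(C)=C/CC/C(C)=C/CCc1ccoc1 | intermediate
28 | (6S,10E,14E)-17-(furan-3-yl)-6,10,14-trimethylheptadeca-10,14-dien-2-yn-4-one | CC#CC(=O)C[C@@H](C)CCC/C(C)=C/CC/C(C)=C/CCc1ccoc1 | intermediate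
29 | (2Z,6S,10E,14E)-17-(furan-3-yl)-2-iodo-6,10,14-trimethylheptadeca-2,10,14-trien-4-one | C/C(I)=C/C(=O)C[C@@H](C)CCC/C(C)=C/CC/C(C)=C/CCc1ccoc1 | intermediate
30 | (5Z)-5-[(2S,6E,10E)-13-(furan-3-yl)-2,6,10-trimethyltrideca-6,10-dien-1-ylidene]-3-methylfuran-2(5H)-one | CC1=C/C(=C/[C@@H](C)CCC/C(C)=C/CC/C(C)=C/CCc2ccoc2)OC1=O | target

## Step count and risks

Total step count: 20.
Longest linear sequence: 17 (steps 4 to 20, from furan-3-carbaldehyde).

**Step 20 (carbonylative lactonisation).**
- Loss of the C6 proton may be slow, so the acylpalladium could add to the ketone and be diverted to reduction or dimerisation.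
- The vinyl iodide may isomerise from Z to E before oxidative addition.
- Long heating with base may erode the configuration at C7.

The fallback separates the C–C bond formation from the ring closure. It sets out from 29.
1. Palladium-catalysed methoxycarbonylation (PdCl2(PPh3)2, CO, MeOH, Et3N, rt to 40 °C), in which methanol intercepts the acylpalladium, should give methyl (2Z,6S,10E,14E)-17-(furan-3-yl)-2,6,10,14-tetramethyl-4-oxoheptadeca-2,10,14-trienoate F1.
2. LiOH in THF/H2O at 0 °C followed by acidification should give the ring tautomer of the keto acid, 5-[(2S,6E,10E)-13-(furan-3-yl)-2,6,10-trimethyltrideca-6,10-dien-1-yl]-5-hydroxy-3-methylfuran-2(5H)-one F2.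
3. Ac2O, Et3N and DMAP should convert this to 2-[(2S,6E,10E)-13-(furan-3-yl)-2,6,10-trimethyltrideca-6,10-dien-1-yl]-4-methyl-5-oxo-2,5-dihydrofuran-2-yl acetate F3.
4. F3 should lose acetic acid on gentle warming in the same medium to the more stable Z alkylidene lactone, and the route comes back at 30.

**Step 14 (Barton reductive decarboxylation).**
- Reversible addition of thiyl radicals to C11=C12 or C15=C16, or reversible 3-exo closure of the C9 radical, may erode the E geometry.
- Thiol–ene addition may compete.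
- Recombination within the solvent cage, or premature decay of the light-sensitive ester, may lower the conversion.

The fallback lets the carboxyl leave by an ionic path in the flask of the sigmatropic step. It sets out from 18.
1. LiN(i-Pr)2 (2.2 equiv) and then 4-methylbenzenesulfonyl fluoride should place a sulfonyl group on C9. This gives (6E)-9-(furan-3-yl)-2,6-dimethylnona-1,6-dien-3-yl (4R)-6-{[tert-butyl(dimethyl)silyl]oxy}-4-methyl-2-(4-methylbenzenesulfonyl)hexanoate F4. The arrangement at C7 is unchanged; the descriptor changes only because the sulfonyl branch now ranks higher.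
2. Heating with N,O-bis(trimethylsilyl)acetamide and catalytic KOAc in toluene (decarboxylative Claisen rearrangement) should form C9–C10 and the E C11=C12 alkene through the same chair. The carboxylate, now α to the sulfone, loses CO2 and gives tert-butyl{[(3R,7E,11E)-14-(furan-3-yl)-3,7,11-trimethyl-5-(4-methylbenzenesulfonyl)tetradeca-7,11-dien-1-yl]oxy}dimethylsilane F5.
3. Mg in MeOH should cleave the C9–S bond, and the route comes back at 23.

**Step 12 (Ireland–Claisen rearrangement).**
- Silylation may be incomplete or may occur on carbon.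
- The ester enolate may fragment to a ketene and an alkoxide before it is trapped.
- A competing boat transition state may lower the E selectivity.

The fallback makes the same C9–C10 bond by intermolecular enolate alkylation, with the alkene geometry fixed beforehand. It sets out from 16 and 5.
1. Wittig olefination of 16 with ethyl 2-(triphenylphosphoranylidene)propanoate should give ethyl (2E,6E)-9-(furan-3-yl)-2,6-dimethylnona-2,6-dienoate F6.
2. i-Bu2AlH (2.2 equiv) should give (2E,6E)-9-(furan-3-yl)-2,6-dimethylnona-2,6-dien-1-ol F7.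
3. An Appel reaction (CBr4, PPh3) should give 3-[(3E,7E)-9-bromo-4,8-dimethylnona-3,7-dien-1-yl]furan F8.
4. The dianion of 5 (LiN(i-Pr)2, 2.2 equiv, THF, −78 to 0 °C) should displace the primary allylic bromide by SN2, and the route comes back at 21.

## Further compounds

F1 | step 20 | methyl (2Z,6S,10E,14E)-17-(furan-3-yl)-2,6,10,14-tetramethyl-4-oxoheptadeca-2,10,14-trienoate | COC(=O)/C(C)=C\C(=O)C[C@@H](C)CCC/C(C)=C/CC/C(C)=C/CCc1ccoc1
F2 | step 20 | 5-[(2S,6E,10E)-13-(furan-3-yl)-2,6,10-trimethyltrideca-6,10-dien-1-yl]-5-hydroxy-3-methylfuran-2(5H)-one | CC1=CC(O)(C[C@@H](C)CCC/C(C)=C/CC/C(C)=C/CCc2ccoc2)OC1=O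
F3 | step 20 | 2-[(2S,6E,10E)-13-(furan-3-yl)-2,6,10-trimethyltrideca-6,10-dien-1-yl]-4-methyl-5-oxo-2,5-dihydrofuran-2-yl acetate | CC1=CC(OC(C)=O)(C[C@@H](C)CCC/C(C)=C/CC/C(C)=C/CCc2ccoc2)OC1=O
F4 | step 14 | (6E)-9-(furan-3-yl)-2,6-dimethylnona-1,6-dien-3-yl (4R)-6-{[tert-butyl(dimethyl)silyl]oxy}-4-methyl-2-(4-methylbenzenesulfonyl)hexanoate | CC(C)(C)[Si](C)(C)OCC[C@@H](C)CC(C(=O)OC(CC/C(C)=C/CCc1ccoc1)C(C)=C)S(=O)(=O)c1ccc(C)cc1
F5 | step 14 | tert-butyl{[(3R,7E,11E)-14-(furan-3-yl)-3,7,11-trimethyl-5-(4-methylbenzenesulfonyl)tetradeca-7,11-dien-1-yl]oxy}dimethylsilane | CC(C)(C)[Si](C)(C)OCC[C@@H](C)CC(S(=O)(=O)c1ccc(C)cc1)C/C(C)=C/CC/C(C)=C/CCc1ccoc1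
F6 | step 12 | ethyl (2E,6E)-9-(furan-3-yl)-2,6-dimethylnona-2,6-dienoate | CCOC(=O)/C(C)=C/CC/C(C)=C/CCc1ccoc1
F7 | step 12 | (2E,6E)-9-(furan-3-yl)-2,6-dimethylnona-2,6-dien-1-ol | OC/C(C)=C/CC/C(C)=C/CCc1ccoc1
F8 | step 12 | 3-[(3E,7E)-9-bromo-4,8-dimethylnona-3,7-dien-1-yl]furan | BrC/C(C)=C/CC/C(C)=C/CCc1ccoc1
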